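## Structural features

The target is a 4→8 biflavanoid. The upper unit is a 3-deoxyflavan (phloroglucinol ring A fused to pyran ring C through C4a/C8a, catechol ring B on C2). The lower unit is (+)-catechin (rings D, F, E), joined through the C4–C8′ bond (primed locants are lower-unit atoms). The upper unit has two stereocentres, C2 (S) and C4 (S), in a 1,3-relation across the C3 methylene with the two aryl groups cis. The lower unit has the adjacent trans pair C2′ (R)/C3′ (S) of natural (+)-catechin. Fragile elements are the nine phenolic hydroxyls (two catechols, two phloroglucinol-type rings open to oxidation and C-alkylation), the doubly benzylic, acid-labile C4–C8′ bond, and the benzylic ethers O1–C2 and O1′–C2′. The real difficulty is C4: a diarylmethine flanked by four ortho oxygens, with no C3 substituent to relay stereocontrol and with C6′ competing with C8′ in any electrophilic coupling. The key step exploits ring A as a 2-alkylphloroglucinol. While O1–C2 is open it has a local mirror plane through C4a and C7, so C5 and C8a (and C6 and C8) are equivalent. Ring A can therefore be folded from a malonate (C5–C4a–C8a) that already carries stereodefined C4 and a 3-oxoglutarate (C6–C7–C8). Either ortho hydroxyl then closes ring C.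

## Logic of the disconnections

**20 ⇒ 19.** Seven benzyl O–C bonds are cut. All B-, D- and E-ring oxygens and O3′ stay masked to the end so that no oxidisable polyphenol is carried through the route. The forward step must be neutral hydrogenolysis that spares O1–C2, O1′–C2′ and C4–C8′.

**19 ⇒ 17 (through 18).** Two carboxyl carbons are added back at C6 and C8. They are the residue of the three-carbon building block, and they block ring A during ring closure. The forward step must hydrolyse two hindered esters and decarboxylate without touching C2 or C4.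

**17 ⇒ 16.** O1–C2 is cut. Ring C is closed late, when the two ortho hydroxyls are equivalent, so there is no regiochemical question. C2 is traced to a carbinol of opposite configuration. The forward step must be a clean SN2 etherification.

**16 ⇒ 15.** The O–Si bond is restored. The carbinol must be masked while the malonate is present. The forward step is a mild fluoride cleavage.

**15 ⇒ 13 + 14.** C5–C6 and C8–C8a are cut. Ring A falls apart into a malonate and a 3-oxoglutarate, so the hexasubstituted arene is traded for two acyclic diesters and all regiochemistry disappears. The forward step needs twofold C-acylation of a keto-diester by a hindered, enolisable malonate.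

**13 ⇒ 11 (through 12).** The C2–H bond and the silyl ether are removed. C2 becomes a ketone that also served as the acceptor for setting C4. The forward step needs reagent-controlled hydride delivery and silylation before the hydroxyl can attack a malonate ester.

**11 ⇒ 9 + 10.** The C4–C4a bond is cut. C4 is created by conjugate addition, the one point where a catalyst sets this centre. The forward step needs Re-face addition to a hindered, electron-rich enone.

**9 ⇒ 6 + 8.** The C3=C4 bond is cut by a retro-aldol condensation into an aldehyde and a methyl ketone. The forward step needs only E geometry.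

**6 ⇒ 4 ⇒ 3 ⇒ 1.** The C8′–CHO bond, then C8′–Br, then five benzyl ethers are removed, which leads to the chiral-pool starting material. The forward steps need C8′ over C6′ selectivity, supplied by bromination.

**8 ⇒ 7.** Two benzyl ethers are removed.

## Other disconnections considered

**Alternative 1:** The cut removes O1–C2 and C2–C3. C2 with ring B becomes 3,4-bis(benzyloxy)benzaldehyde A2, and the rest is the 1,1-diarylethylene phenol A1, in which ring A is already bonded to the catechin unit through the future C4.
- Forward step: a confined chiral Brønsted acid (an imidodiphosphorimidate) would condense the phenol of A1 with A2 to an oxocarbenium ion. The terminal alkene carbon would attack it, and proton loss would give the flav-3-ene A3 with C2 set by the catalyst. Hydrogenation from the face opposite ring B would then create C4 with the 2,4-cis relation and remove all benzyl groups in the same operation.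
- In favour: high convergence, C2 made catalytically in the ring-forming event, and a one-step finish.
- Against: A1 is a tetra-ortho-substituted, very electron-rich alkene that strong acid can protonate at its terminal carbon. A2 is a deactivated aldehyde. The bulky benzylated catechin residue is unlikely to fit a confined catalyst pocket. The C2 configuration of a 2-aryl-2H-chromene can be lost by reversible electrocyclic ring opening or by acid ionisation.
- Comparison: on structure, both plans derive the cis relation from a late event (hydrogenation there, SN2 inversion here), but the chosen plan sets C4 and C2 in two independent reagent-controlled steps. On mechanism, Alternative 1 runs cationic chemistry next to the acid-labile diarylmethine region, while the chosen plan is basic or neutral throughout. On step economy Alternative 1 is the better plan, and on convergence as well.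

**Alternative 2:** The cut removes C4–C4a and O1–C2. The pieces are 3,5-bis(benzyloxy)phenol A4 and the enone 9 of the chosen route.
- Forward step: the ortho carbon of A4 adds to the beta carbon of 9 (Friedel–Crafts conjugate addition under a chiral acid or bifunctional catalyst). The phenol oxygen then condenses with the ketone to give the flav-2-ene A5. Hydrogenation from the face opposite the C4 substituent would give the 2,4-cis flavan and cleave the benzyl ethers.
- In favour: the reaction type is established for electron-rich phenols and chalcones. No redox or inversion step is needed for C2. The sequence from 9 is two steps against seven in the chosen plan, so on step economy it is clearly the better plan.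
- Against: A4 can also react at the carbon para to its hydroxyl, which is equally activated and cannot cyclise. Enantiocontrol at C4 has to be achieved on the same hindered, deactivated enone (a risk equal to that of step 6 of the chosen plan). The 2-aryl-4H-chromene is an enol ether prone to acid-induced disproportionation and air oxidation. C2 then depends on substrate-controlled hydrogenation in competition with hydrogenolysis of O1–C2.
- Comparison: on structure, the chosen plan removes the ring A regiochemical question through local symmetry and sets C2 by a reagent. On mechanism, both rely on a first-of-kind event on the same enone or its adduct. Alternative 2 wins on length and atom economy, and the chosen plan wins on independence and security of the two stereocentres.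

**Alternative 3:** The cut removes C3–C4. The precursor is the diaryl ketone A6, whose ring A oxygen carries the chiral 2-iodo-1-arylethyl group that supplies O1, C2 and C3.
- Forward step: SmI2 (divalent samarium) with HMPA reduces the ketone to a ketyl and the primary iodide to a radical or organosamarium. The C3–C4 bond forms and gives the 4-aryl-flavan-4-ol A7. Reductive removal of the tertiary hydroxyl through the planar C4 cation, with hydride entering anti to ring B, would converge both C4 epimers on the cis flavan.
- In favour: C2 comes from a simple enantiopure two-carbon unit. The ring-forming step has no stereochemical demand, in which it equals the chosen key step. Ketyl–halide Barbier closures tolerate tertiary, hindered centres.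
- Against: the reduced C3 centre is beta to the aryloxy group on C2, so reductive beta-elimination (loss of the phenoxide) is the expected competing path. The tetra-ortho-substituted benzophenone is twisted and hindered toward C–C bond formation. Preparing A6 requires etherifying a hindered ortho-acyl phenol with a secondary benzylic electrophile. The deoxygenation adds a cationic step at C4.
- Comparison: on structure, both plans postpone ring C. On mechanism, the chosen plan has no beta-leaving group and no cation at C4. On step economy the two are similar, with Alternative 3 somewhat more convergent, which is a point in its favour.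

Key step: step 8

Assumptions and remarks on the chemistry:
- "PBC-8-yl" stands for the penta-O-benzylcatechin-8-yl group, (2R,3S)-3,5,7-tris(benzyloxy)-2-[3,4-bis(benzyloxy)phenyl]chroman-8-yl.
- The (2S) descriptor of the upper unit corresponds spatially to the (2R) series of flavan-3-ols. The target is 2,4-cis.
- In step 6 the thiourea pseudoenantiomer used is the one that directs malonate to the Re face of the enone beta carbon, giving (S) at C4.
- Compounds 13 and 15 carry the (R)-carbinol, which is the antipode required at that carbon because O1–C2 is formed with inversion. C4 has the target configuration throughout.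
- Relative to the simplest end-game, the ester groups are deliberately kept until after ring closure, where they block C6 and C8.

## Route

Step 1
Reactants: 1 (+)-catechin
Product: 3 3,5,7,3′,4′-penta-O-benzyl-(+)-catechin, (2R,3S)-3,5,7-tris(benzyloxy)-2-[3,4-bis(benzyloxy)phenyl]chromane, via tetra-O-benzylcatechin 2 (not isolated)
Conditions: BnBr (4.4 equiv), K2CO3, DMF, 0 °C → rt; then NaH, BnBr (1.5 equiv), 0 °C → rt
Reagents that add atoms: benzyl bromide, BrCc1ccccc1
Why: Williamson etherification; the mild carbonate stage caps the four phenols with little C-benzylation or C2 epimerisation, and NaH is added only afterwards for the secondary C3 hydroxyl.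

Step 2
Reactants: 3 penta-O-benzylcatechin
Product: 4 8-bromo-penta-O-benzylcatechin, (2R,3S)-8-bromo-3,5,7-tris(benzyloxy)-2-[3,4-bis(benzyloxy)phenyl]chromane
Conditions: NBS, CH2Cl2, −40 °C → rt
Reagents that add atoms: N-bromosuccinimide, O=C1CCC(=O)N1Br
Why: Electrophilic aromatic bromination; in benzylated catechins ring D reacts far faster than ring E, and C8 is the established preferred site over C6.

Step 3
Reactants: 4 8-bromo-penta-O-benzylcatechin
Product: 6 penta-O-benzylcatechin-8-carbaldehyde, via 8-lithio-penta-O-benzylcatechin 5 (not isolated)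
Conditions: n-BuLi, THF, −78 °C; DMF, −78 → 0 °C; H2O
Reagents that add atoms: N,N-dimethylformamide, CN(C)C=O
Why: Bromine–lithium exchange followed by formylation with DMF; the position is fixed by the bromide, and at −78 °C the benzyl ethers are not metalated.

Step 4
Reactants: 7 3′,4′-dihydroxyacetophenone
Product: 8 3′,4′-bis(benzyloxy)acetophenone, 1-[3,4-bis(benzyloxy)phenyl]ethan-1-one
Conditions: BnBr, K2CO3, DMF, 60 °C
Reagents that add atoms: benzyl bromide, BrCc1ccccc1
Why: Williamson etherification of the catechol; the methyl ketone is not alkylated by carbonate.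

Step 5
Reactants: 6 penta-O-benzylcatechin-8-carbaldehyde; 8 3′,4′-bis(benzyloxy)acetophenone
Product: 9 (E)-1-[3,4-bis(benzyloxy)phenyl]-3-(PBC-8-yl)prop-2-en-1-one
Conditions: KOH, EtOH–THF, 40 °C
Reagents that add atoms: none
Why: Claisen–Schmidt condensation; 2,6-dialkoxybenzaldehydes are non-enolisable and condense with acetophenones, and dehydration gives the conjugated E-enone.

Step 6
Reactants: 9 (E)-enone; 10 dimethyl malonate
Product: 11 dimethyl 2-[(1S)-3-[3,4-bis(benzyloxy)phenyl]-3-oxo-1-(PBC-8-yl)propyl]malonate
Conditions: 10 (5 equiv), 9-epi-quinidine- or 9-epi-quinine-derived N-[3,5-bis(trifluoromethyl)phenyl]thiourea (10 mol%, pseudoenantiomer chosen for the drawn configuration), toluene, 40 °C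
Reagents that add atoms: none
Why: Catalytic asymmetric Michael addition of a malonate to a chalcone; the thiourea binds the enone carbonyl and the quinuclidine delivers the malonate to the Re face of the beta carbon, setting C4 (S) under catalyst control because the catechin stereocentres are remote.

Step 7
Reactants: 11 keto malonate
Product: 13 dimethyl 2-[(1S,3R)-3-[3,4-bis(benzyloxy)phenyl]-3-(tert-butyldimethylsilyloxy)-1-(PBC-8-yl)propyl]malonate, via hydroxy malonate 12 (not isolated)
Conditions: (S)-2-methyl-CBS-oxazaborolidine (0.3 equiv), BH3·SMe2, THF, −20 °C; MeOH, evaporate; TBSOTf, 2,6-lutidine, CH2Cl2, −78 → 0 °C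
Reagents that add atoms: tert-butyldimethylsilyl triflate, CC(C)(C)[Si](C)(C)OS(=O)(=O)C(F)(F)F
Why: Corey–Bakshi–Shibata reduction; with the aryl as the large and the methylene as the small group, the (S)-catalyst should give the (R)-carbinol (as acetophenone gives (R)-1-phenylethanol) and the esters are inert to borane at this temperature. Silylation in the same flask caps the hydroxyl before it can lactonise onto a malonate ester.

Step 8
Reactants: 13 silyloxy malonate; 14 dimethyl 3-oxopentanedioate
Product: 15 dimethyl 5-[(1S,3R)-3-[3,4-bis(benzyloxy)phenyl]-3-(tert-butyldimethylsilyloxy)-1-(PBC-8-yl)propyl]-2,4,6-trihydroxybenzene-1,3-dicarboxylate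
Conditions: 14 (4 equiv), Mg(OMe)2 (2 equiv), MeOH–toluene, 65 → 105 °C with slow distillation of MeOH, argon; then 0.5 M HCl, 0 °C
Reagents that add atoms: none
Why: Proposed new method: the magnesium enolate chelate of 14 attacks a malonate ester carbonyl of 13 that is activated by coordination to the same metal ion (intermolecular Claisen condensation, forming C5–C6), and the second alpha carbon of 14 then closes onto the remaining malonate ester in a Dieckmann condensation (forming C8–C8a). The 2,4-bis(methoxycarbonyl)cyclohexane-1,3,5-trione so formed enolises to the phloroglucinol phenoxide, an irreversible aromatisation that pulls the reversible condensations forward. Closest known reaction type: the classical Claisen–Dieckmann cyclocondensation of simple malonate esters with 3-oxoglutarate esters to phloroglucinol carboxylates, which has not been shown for an alpha-branched, fully elaborated malonate. Ring A is the only ring closed, by 6-exo-trig attack of a carbon enolate on an ester carbonyl. No stereocentre is formed; C4 is beta to the reacting carbonyls, has no acidic hydrogen and, with C2 held as a silyl ether, no retro-Michael exit, so it should pass unchanged. The selectivity required is C- over O-acylation: magnesium chelation favours carbon attack, and under methoxide an O-acylated enol lactone is reopened, the aromatic product being the only sink. Keeping methoxide at one equivalent per molecule of 14, the more acidic partner, leaves the malonate largely un-ionised and therefore electrophilic, and removal of methanol shifts both condensations. Regiochemistry cannot arise because the two malonate carbonyls and the two alpha carbons of 14 are pairwise equivalent.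

Step 9
Reactants: 15 ring A diester silyl ether
Product: 16 dimethyl 5-[(1S,3R)-3-[3,4-bis(benzyloxy)phenyl]-3-hydroxy-1-(PBC-8-yl)propyl]-2,4,6-trihydroxybenzene-1,3-dicarboxylate
Conditions: TBAF, AcOH (1:1), THF, 0 °C → rt
Reagents that add atoms: none
Why: Fluoride cleavage of a secondary silyl ether; acetic acid buffers the acidic ester-flanked phenols and avoids acid that could ionise the electron-rich benzylic carbinol.

Step 10
Reactants: 16 triol diester carbinol
Product: 17 dimethyl (2S,4S)-2-[3,4-bis(benzyloxy)phenyl]-5,7-dihydroxy-4-(PBC-8-yl)chromane-6,8-dicarboxylate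
Conditions: PPh3, DIAD, toluene–THF, −20 → 0 °C
Reagents that add atoms: none
Why: Mitsunobu etherification; either of the two equivalent ortho hydroxyls displaces the oxyphosphonium group in a 6-exo-tet SN2 closure, inverting (R) to (2S) and placing both aryl groups equatorial (2,4-cis). The esters make the phenols acidic enough for the betaine and block C6 and C8 against C-alkylation and against attack by the azodicarboxylate.

Step 11
Reactants: 17 flavan diester
Product: 19 (2S,4S)-2-[3,4-bis(benzyloxy)phenyl]-4-(PBC-8-yl)chromane-5,7-diol, via flavan-6,8-dicarboxylic acid 18 (not isolated)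
Conditions: KOH, MeOH–H2O–1,4-dioxane, 85 °C, argon; then 1 M HCl to pH 3, 50 °C
Reagents that add atoms: none
Why: Saponification followed by protodecarboxylation of the 2,4-dihydroxy-6-alkoxybenzoic acids through ipso protonation, the classical last stage of phloroglucinol syntheses; the benzyl ethers survive and neither C2 nor C4 has an acidic hydrogen.

Step 12
Reactants: 19 hepta-O-benzyl biflavan
Product: 20 CNP0180676.1, (2R,3S)-2-(3,4-dihydroxyphenyl)-8-[(2S,4S)-2-(3,4-dihydroxyphenyl)-5,7-dihydroxychroman-4-yl]chromane-3,5,7-triol
Conditions: H2 (1 atm), Pd(OH)2 on carbon, THF–MeOH–H2O, rt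
Reagents that add atoms: none
Why: Catalytic hydrogenolysis of the seven benzyl ethers under neutral conditions, as used for benzylated proanthocyanidins; the cyclic benzylic ethers O1–C2 and O1′–C2′ and the C4–C8′ bond are expected to survive.

## Compound list

1 | (+)-catechin | Oc1cc(O)c2c(c1)O[C@H](c1ccc(O)c(O)c1)[C@@H](O)C2 | starting material
2 | 5,7,3′,4′-tetra-O-benzyl-(+)-catechin | C(c9ccccc9)Oc1cc(OCc9ccccc9)c2c(c1)O[C@H](c3ccc(OCc9ccccc9)c(OCc9ccccc9)c3)[C@@H](O)C2 | intermediate (not isolated)
3 | 3,5,7,3′,4′-penta-O-benzyl-(+)-catechin | C(c9ccccc9)Oc1cc(OCc9ccccc9)c2c(c1)O[C@H](c3ccc(OCc9ccccc9)c(OCc9ccccc9)c3)[C@@H](OCc9ccccc9)C2 | intermediate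
4 | 8-bromo-penta-O-benzylcatechin | Brc4c(OCc9ccccc9)cc(OCc9ccccc9)c5c4O[C@H](c3ccc(OCc9ccccc9)c(OCc9ccccc9)c3)[C@@H](OCc9ccccc9)C5 | intermediate
5 | 8-lithio-penta-O-benzylcatechin | [Li]c4c(OCc9ccccc9)cc(OCc9ccccc9)c5c4O[C@H](c3ccc(OCc9ccccc9)c(OCc9ccccc9)c3)[C@@H](OCc9ccccc9)C5 | intermediate (not isolated)
6 | penta-O-benzylcatechin-8-carbaldehyde | O=Cc4c(OCc9ccccc9)cc(OCc9ccccc9)c5c4O[C@H](c3ccc(OCc9ccccc9)c(OCc9ccccc9)c3)[C@@H](OCc9ccccc9)C5 | intermediate
7 | 3′,4′-dihydroxyacetophenone | CC(=O)c1ccc(O)c(O)c1 | starting material
8 | 3′,4′-bis(benzyloxy)acetophenone | CC(=O)c1ccc(OCc2ccccc2)c(OCc2ccccc2)c1 | intermediate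
9 | (E)-1-[3,4-bis(benzyloxy)phenyl]-3-(PBC-8-yl)prop-2-en-1-one | O=C(/C=C/c4c(OCc9ccccc9)cc(OCc9ccccc9)c5c4O[C@H](c3ccc(OCc9ccccc9)c(OCc9ccccc9)c3)[C@@H](OCc9ccccc9)C5)c1ccc(OCc2ccccc2)c(OCc2ccccc2)c1 | intermediate
10 | dimethyl malonate | COC(=O)CC(=O)OC | starting material
11 | dimethyl 2-[(1S)-3-[3,4-bis(benzyloxy)phenyl]-3-oxo-1-(PBC-8-yl)propyl]malonate | O=C(C[C@@H](C(C(=O)OC)C(=O)OC)c4c(OCc9ccccc9)cc(OCc9ccccc9)c5c4O[C@H](c3ccc(OCc9ccccc9)c(OCc9ccccc9)c3)[C@@H](OCc9ccccc9)C5)c1ccc(OCc2ccccc2)c(OCc2ccccc2)c1 | intermediate
12 | dimethyl 2-[(1S,3R)-3-[3,4-bis(benzyloxy)phenyl]-3-hydroxy-1-(PBC-8-yl)propyl]malonate | O[C@@H](c3ccc(OCc9ccccc9)c(OCc9ccccc9)c3)C[C@@H](C(C(=O)OC)C(=O)OC)c4c(OCc9ccccc9)cc(OCc9ccccc9)c5c4O[C@H](c3ccc(OCc9ccccc9)c(OCc9ccccc9)c3)[C@@H](OCc9ccccc9)C5 | intermediate (not isolated)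
13 | dimethyl 2-[(1S,3R)-3-[3,4-bis(benzyloxy)phenyl]-3-(tert-butyldimethylsilyloxy)-1-(PBC-8-yl)propyl]malonate | CC(C)(C)[Si](C)(C)O[C@@H](c3ccc(OCc9ccccc9)c(OCc9ccccc9)c3)C[C@@H](C(C(=O)OC)C(=O)OC)c4c(OCc9ccccc9)cc(OCc9ccccc9)c5c4O[C@H](c3ccc(OCc9ccccc9)c(OCc9ccccc9)c3)[C@@H](OCc9ccccc9)C5 | intermediate
14 | dimethyl 3-oxopentanedioate | COC(=O)CC(=O)CC(=O)OC | starting material
15 | dimethyl 5-[(1S,3R)-3-[3,4-bis(benzyloxy)phenyl]-3-(tert-butyldimethylsilyloxy)-1-(PBC-8-yl)propyl]-2,4,6-trihydroxybenzene-1,3-dicarboxylate | CC(C)(C)[Si](C)(C)O[C@@H](c3ccc(OCc9ccccc9)c(OCc9ccccc9)c3)C[C@@H](c1c(O)c(C(=O)OC)c(O)c(C(=O)OC)c1O)c4c(OCc9ccccc9)cc(OCc9ccccc9)c5c4O[C@H](c3ccc(OCc9ccccc9)c(OCc9ccccc9)c3)[C@@H](OCc9ccccc9)C5 | intermediate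
16 | dimethyl 5-[(1S,3R)-3-[3,4-bis(benzyloxy)phenyl]-3-hydroxy-1-(PBC-8-yl)propyl]-2,4,6-trihydroxybenzene-1,3-dicarboxylate | O[C@@H](c3ccc(OCc9ccccc9)c(OCc9ccccc9)c3)C[C@@H](c1c(O)c(C(=O)OC)c(O)c(C(=O)OC)c1O)c4c(OCc9ccccc9)cc(OCc9ccccc9)c5c4O[C@H](c3ccc(OCc9ccccc9)c(OCc9ccccc9)c3)[C@@H](OCc9ccccc9)C5 | intermediate
17 | dimethyl (2S,4S)-2-[3,4-bis(benzyloxy)phenyl]-5,7-dihydroxy-4-(PBC-8-yl)chromane-6,8-dicarboxylate | Oc1c(C(=O)OC)c(O)c2c(c1C(=O)OC)O[C@H](c3ccc(OCc9ccccc9)c(OCc9ccccc9)c3)C[C@@H]2c4c(OCc9ccccc9)cc(OCc9ccccc9)c5c4O[C@H](c3ccc(OCc9ccccc9)c(OCc9ccccc9)c3)[C@@H](OCc9ccccc9)C5 | intermediate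
18 | (2S,4S)-2-[3,4-bis(benzyloxy)phenyl]-5,7-dihydroxy-4-(PBC-8-yl)chromane-6,8-dicarboxylic acid | Oc1c(C(=O)O)c(O)c2c(c1C(=O)O)O[C@H](c3ccc(OCc9ccccc9)c(OCc9ccccc9)c3)C[C@@H]2c4c(OCc9ccccc9)cc(OCc9ccccc9)c5c4O[C@H](c3ccc(OCc9ccccc9)c(OCc9ccccc9)c3)[C@@H](OCc9ccccc9)C5 | intermediate (not isolated)
19 | (2S,4S)-2-[3,4-bis(benzyloxy)phenyl]-4-(PBC-8-yl)chromane-5,7-diol | Oc1cc(O)c2c(c1)O[C@H](c3ccc(OCc9ccccc9)c(OCc9ccccc9)c3)C[C@@H]2c4c(OCc9ccccc9)cc(OCc9ccccc9)c5c4O[C@H](c3ccc(OCc9ccccc9)c(OCc9ccccc9)c3)[C@@H](OCc9ccccc9)C5 | intermediate
20 | CNP0180676.1, (2R,3S)-2-(3,4-dihydroxyphenyl)-8-[(2S,4S)-2-(3,4-dihydroxyphenyl)-5,7-dihydroxychroman-4-yl]chromane-3,5,7-triol | Oc1cc(O)c2c(c1)O[C@H](c1ccc(O)c(O)c1)C[C@@H]2c1c(O)cc(O)c2c1O[C@H](c1ccc(O)c(O)c1)[C@@H](O)C2 | target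

## Step count and least certain steps

Total: 12 steps. Longest linear sequence: 11 steps (steps 1, 2, 3, 5, 6, 7, 8, 9, 10, 11, 12 from (+)-catechin); step 4 is a one-step side branch.

**Step 8 (key step).** The most likely failure is that the first Claisen acylation does not start: the alpha-branched malonate esters are hindered, and the chelated enolate of 14 is a weak nucleophile that may instead consume itself by self-condensation. Lesser risks are diversion into O-acylated enol lactones that do not reopen and loss of the silyl group at 105 °C.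

The fallback uses known chemistry only and introduces ring A as a preformed arene instead of building it. It sets out from aldehyde 6 (with ketone 8) and comes back to the route at 19.
- Phloroglucinol is converted with MOMCl and i-Pr2NEt into 1,3,5-tris(methoxymethoxy)benzene F1.
- Directed ortho-lithiation of F1 (n-BuLi, THF, 0 °C) and addition to 6 gives the diarylmethanol F2.
- Ketone 8 is converted (TMSCl, NaI, Et3N, MeCN) into its trimethylsilyl enol ether F3.
- A catalytic Lewis acid (Bi(OTf)3, CH2Cl2–MeCN, −20 °C) ionises F2 to the strongly stabilised diarylmethyl cation, which F3 captures in an SN1 alkylation to give the beta,beta-diaryl ketone F4.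
- This bond formation does not control C4. The two C4 epimers are diastereomers because of the catechin unit and would be separated by chromatography; the (S)-epimer is carried on.
- NaBH4 reduces F4 to the alcohol F5 (carbinol configuration immaterial).
- HCl in MeOH at 40 °C removes the three methoxymethyl groups and closes ring C through the benzylic cation under equilibrating conditions. The diequatorial 2,4-cis flavan 19 is expected to predominate.

**Step 6.** The most likely failure is slow or poorly face-selective addition, because the beta-aryl group is twisted and strongly electron-donating, with erosion of C4 purity by retro-Michael reaction on long exposure to base. The fallback reverses the roles of the partners. It sets out from 6 and 10 and returns at 11.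
- Knoevenagel condensation (piperidine, AcOH, toluene, water removal) gives dimethyl 2-[(PBC-8-yl)methylidene]malonate F6.
- A catalytic enantioselective Mukaiyama–Michael addition of the silyl enol ether F3 follows, using the Cu(SbF6)2 complex (divalent copper) of 2,2′-isopropylidenebis(4-tert-butyl-2-oxazoline) in CH2Cl2 at −40 °C with aqueous work-up. The ligand antipode is chosen for (S) at C4. This delivers 11.

**Step 7.** The most likely failure is lactonisation of the free carbinol 12 onto a malonate ester before silyl transfer is complete. The fallback accepts this and uses the lactone as internal protection. It sets out from 12 and returns at 16.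
- Brief treatment of 12 with catalytic DBU closes it to methyl (4S,6R)-6-[3,4-bis(benzyloxy)phenyl]-2-oxo-4-(PBC-8-yl)tetrahydro-2H-pyran-3-carboxylate F7.
- F7 is submitted to the step 8 conditions in place of 13. Its lactone carbonyl is the more reactive acyl donor, and the ring-opened hydroxy diester is in equilibrium with it in methanol.
- Either way both malonyl carbons end in ring A, and 16 results directly. Steps 7 (silylation part) and 9 are then unnecessary.

**Step 10.** The most likely failure is partial loss of stereochemical fidelity, because the oxyphosphonium ion of a para-alkoxybenzylic alcohol can ionise before the phenoxide attacks; elimination toward the styrene is the related path. The fallback abandons inversion control for thermodynamic control. It sets out from 16 and returns at 17 without new isolated compounds.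
- Catalytic acid (pyridinium p-toluenesulfonate, or BF3·OEt2 at −40 °C, CH2Cl2) generates the benzylic cation reversibly.
- Ring closure by the ortho hydroxyl should favour the 2,4-cis isomer 17, with both aryl groups equatorial. Ring A is deactivated by its two esters, which protects the C4–C8′ bond.
- In that variant the reduction in step 7 need not be enantioselective.

## Further compounds

F1 | step 8 | 1,3,5-tris(methoxymethoxy)benzene | COCOc1cc(OCOC)cc(OCOC)c1
F2 | step 8 | (PBC-8-yl)[2,4,6-tris(methoxymethoxy)phenyl]methanol (both carbinol epimers) | OC(c1c(OCOC)cc(OCOC)cc1OCOC)c4c(OCc9ccccc9)cc(OCc9ccccc9)c5c4O[C@H](c3ccc(OCc9ccccc9)c(OCc9ccccc9)c3)[C@@H](OCc9ccccc9)C5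
F3 | step 8 | 1-[3,4-bis(benzyloxy)phenyl]-1-(trimethylsilyloxy)ethene | C=C(O[Si](C)(C)C)c1ccc(OCc2ccccc2)c(OCc2ccccc2)c1
F4 | step 8 | (3S)-1-[3,4-bis(benzyloxy)phenyl]-3-(PBC-8-yl)-3-[2,4,6-tris(methoxymethoxy)phenyl]propan-1-one | O=C(C[C@@H](c1c(OCOC)cc(OCOC)cc1OCOC)c4c(OCc9ccccc9)cc(OCc9ccccc9)c5c4O[C@H](c3ccc(OCc9ccccc9)c(OCc9ccccc9)c3)[C@@H](OCc9ccccc9)C5)c1ccc(OCc2ccccc2)c(OCc2ccccc2)c1
F5 | step 8 | (3S)-1-[3,4-bis(benzyloxy)phenyl]-3-(PBC-8-yl)-3-[2,4,6-tris(methoxymethoxy)phenyl]propan-1-ol (both carbinol epimers) | OC(C[C@@H](c1c(OCOC)cc(OCOC)cc1OCOC)c4c(OCc9ccccc9)cc(OCc9ccccc9)c5c4O[C@H](c3ccc(OCc9ccccc9)c(OCc9ccccc9)c3)[C@@H](OCc9ccccc9)C5)c1ccc(OCc2ccccc2)c(OCc2ccccc2)c1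
F6 | step 6 | dimethyl 2-[(PBC-8-yl)methylidene]malonate | COC(=O)C(=Cc4c(OCc9ccccc9)cc(OCc9ccccc9)c5c4O[C@H](c3ccc(OCc9ccccc9)c(OCc9ccccc9)c3)[C@@H](OCc9ccccc9)C5)C(=O)OC
F7 | step 7 | methyl (4S,6R)-6-[3,4-bis(benzyloxy)phenyl]-2-oxo-4-(PBC-8-yl)tetrahydro-2H-pyran-3-carboxylate (C3 epimerisable, unassigned) | COC(=O)C1C(=O)O[C@@H](c3ccc(OCc9ccccc9)c(OCc9ccccc9)c3)C[C@@H]1c4c(OCc9ccccc9)cc(OCc9ccccc9)c5c4O[C@H](c3ccc(OCc9ccccc9)c(OCc9ccccc9)c3)[C@@H](OCc9ccccc9)C5
F0 | step 10 | none | none
A1 | alternative 1 | 3,5-bis(benzyloxy)-2-[1-(PBC-8-yl)ethenyl]phenol | C=C(c1c(O)cc(OCc2ccccc2)cc1OCc1ccccc1)c4c(OCc9ccccc9)cc(OCc9ccccc9)c5c4O[C@H](c3ccc(OCc9ccccc9)c(OCc9ccccc9)c3)[C@@H](OCc9ccccc9)C5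
A2 | alternative 1 | 3,4-bis(benzyloxy)benzaldehyde | O=Cc1ccc(OCc2ccccc2)c(OCc2ccccc2)c1
A3 | alternative 1 | nona-O-benzyl flav-3-ene (2,4-diaryl-2H-chromene) with the target configuration at C2 | C(c9ccccc9)Oc1cc(OCc9ccccc9)c2c(c1)O[C@H](c3ccc(OCc9ccccc9)c(OCc9ccccc9)c3)C=C2c4c(OCc9ccccc9)cc(OCc9ccccc9)c5c4O[C@H](c3ccc(OCc9ccccc9)c(OCc9ccccc9)c3)[C@@H](OCc9ccccc9)C5
A4 | alternative 2 | 3,5-bis(benzyloxy)phenol | Oc1cc(OCc2ccccc2)cc(OCc2ccccc2)c1
A5 | alternative 2 | nona-O-benzyl flav-2-ene (2,4-diaryl-4H-chromene) with the target configuration at C4 | C(c9ccccc9)Oc1cc(OCc9ccccc9)c2c(c1)OC(c3ccc(OCc9ccccc9)c(OCc9ccccc9)c3)=C[C@@H]2c4c(OCc9ccccc9)cc(OCc9ccccc9)c5c4O[C@H](c3ccc(OCc9ccccc9)c(OCc9ccccc9)c3)[C@@H](OCc9ccccc9)C5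
A6 | alternative 3 | [2,4-bis(benzyloxy)-6-[1-[3,4-bis(benzyloxy)phenyl]-2-iodoethoxy]phenyl](PBC-8-yl)methanone, ether carbon with the target C2 arrangement | O=C(c1c(OCc9ccccc9)cc(OCc9ccccc9)cc1O[C@H](c3ccc(OCc9ccccc9)c(OCc9ccccc9)c3)CI)c4c(OCc9ccccc9)cc(OCc9ccccc9)c5c4O[C@H](c3ccc(OCc9ccccc9)c(OCc9ccccc9)c3)[C@@H](OCc9ccccc9)C5
A7 | alternative 3 | nona-O-benzyl 4-hydroxy derivative of the target (4-aryl-flavan-4-ol) | C(c9ccccc9)Oc1cc(OCc9ccccc9)c2c(c1)O[C@H](c3ccc(OCc9ccccc9)c(OCc9ccccc9)c3)C[C@]2(O)c4c(OCc9ccccc9)cc(OCc9ccccc9)c5c4O[C@H](c3ccc(OCc9ccccc9)c(OCc9ccccc9)c3)[C@@H](OCc9ccccc9)C5
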